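Start with partner.

all flasks: substrate 0.050 M; partner 0.0900 M; time 1.0 h
- north-west: temperature 0 °C
- west: temperature −25 °C
- east: temperature 50 °C
- north-east: temperature 25 °C

    substrate + partner → mono adduct (k1 = 0.030 M⁻¹ s⁻¹, Ea1 = 48.0 kJ mol⁻¹)
    double product ⇌ isomer of the product (K2 = 1.0, k2 = 0.0032 s⁻¹, Ea2 = 95.0 kJ mol⁻¹, ΔH2 = −41.0 kJ mol⁻¹)
    partner → decomposed reagent (k3 = 0.0033 s⁻¹, Ea3 = 90.0 kJ mol⁻¹)
    partner + mono adduct → double product (k4 = 0.053 M⁻¹ s⁻¹, Ea4 = 68.0 kJ mol⁻¹)
    (constants at 25 °C)

* the best flask by amount of double product, in percent of the substrate charged; "all alike" if 1.5 percentage points covers them all (north-west / west / east / north-east / all alike)
* amount of double product at the end, in percent of the substrate charged, north-west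
* amount of double product at the end, in percent of the substrate charged, west
* amount of double product at the end, in percent of the substrate charged, east
* amount of double product at the end, in percent of the substrate charged, north-east

- constants are those at 25 °C; use the activation energies and enthalpies for any other temperature

Partner had two ways open at the start of each flask, both first order in c_partner: it added to substrate, with a life of one over the rate constant times c_substrate, or it decomposed, with a life of one over the constant of decomposition. A further way, addition to mono adduct, opened as mono adduct formed, and I set it aside for the moment. Because c_partner cancelled from the ratio of these two lives, I reckoned on c_substrate. The lives are equal where c_substrate equals the constant of decomposition over that of the first addition. At 0 °C, in north-west, this gave 0.0233 M, and I carried this break-even concentration c* forward.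

The activation energy of decomposition is higher than that of the first addition, so c* climbed with temperature: 0.00362 M in west, 0.110 M in north-east and 0.408 M in east. The charge of 0.050 M lay below c* in north-east and east, so there decomposition was ahead from the start. In north-west and west the charge lay above it.

But c* says nothing of speed. In west the addition life of partner was 9.16 h, longer than the 1.0 h allowed, while in north-west it was 1.09 h. The second addition has a constant like that of the first at 5.4 °C, near north-west's temperature, so I let c* serve for both and committed to north-west.

The forecast also named north-west, with 19.5% there, 0.5% in west, 3.7% in east and 8.2% in north-east, calling it “the best compromise, with partner nearly used up”.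

The simulation put north-west first, with 18.2% of double product, against 0.551% in west, 3.69% in east and 8.23% in north-east. In north-west, substrate stood at 0.0195 M after 1.00 h, below c*, and addition to substrate then took partner at 0.84 times the rate of decomposition.

In the neighbour of north-west with 0.15 M of partner, c* stays 0.0233 M, since c_partner cancels. That flask ended with substrate at 0.00995 M, which is 0.427 of c*, and with 36.7% of double product.

All constants were chosen freely.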